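**Retrosynthetic overview**

1. Last step is hydrogenolysis of a penta-O-benzyl ether. Locants follow 3,3'-bichromane numbering: the 4-methoxyphenyl flavanone is unit 1 (C2, C3, C4), the 4-hydroxyphenyl flavanone is unit 2 (C2', C3', C4'); the target is (2S,3S,2'R,3'S), i.e. unit 1 is 2,3-cis and unit 2 is 2',3'-trans.
2. Key disconnection is C4'–C3': the ring A' aldehyde carbon, as a carbene-bound acyl anion, adds to the β-carbon of an exocyclic enone on unit 1 (intramolecular Stetter). This closes ring C of unit 2 and sets C3' and C3 together.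
3. The Stetter substrate comes from a C2'–O aryl ether bond (Mitsunobu, inversion) between a dibenzyloxysalicylaldehyde and an allylic alcohol. The alcohol comes from an enedione (CBS reduction), which comes from aldol condensation of the unit 1 flavanone with an arylglyoxal (this makes C3=C3').
4. The unit 1 flavanone comes from 5,7-dibenzyloxychromone and 4-methoxyphenylboronic acid (catalytic asymmetric conjugate addition sets C2).
5. Ring order: ring C of unit 1 first (step 1), ring C of unit 2 last (step 8); all benzene rings are bought. In the compounds with the exocyclic C3=C3' alkene, C3 outranks the aryl group at C2, so the unchanged C2 centre reads 2R there and 2S elsewhere.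

Assumption: the facial sense of the two catalyst-controlled steps (steps 2 and 5) is taken from the usual models for these catalysts; if either delivers the antipode, the mirror-image ligand or catalyst is used with no other change.

**Route**

Step 1
Reactants: 1 1-[2,4-bis(benzyloxy)-6-hydroxyphenyl]ethan-1-one
Product: 3 5,7-bis(benzyloxy)-4H-chromen-4-one, via enaminone 2 (not isolated)
Conditions: Me2NCH(OMe)2 (3 equiv), toluene, 100 °C; concentrate; then conc. HCl, CH2Cl2, 40 °C
Reagents that add atoms: N,N-dimethylformamide dimethyl acetal, COC(OC)N(C)C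
Why: Condensation of the methyl ketone with the amide acetal gives the enaminone, and acid-promoted addition–elimination by the ortho phenol (enaminone route to chromones) closes ring C of unit 1; no stereocentre is formed.

Step 2
Reactants: 3 5,7-bis(benzyloxy)-4H-chromen-4-one; 4 (4-methoxyphenyl)boronic acid
Product: 5 (2S)-5,7-bis(benzyloxy)-2-(4-methoxyphenyl)chroman-4-one
Conditions: Pd(OCOCF3)2 (5 mol%), (R)-4-tert-butyl-2-(pyridin-2-yl)-4,5-dihydrooxazole (6 mol%), NH4PF6 (30 mol%), H2O (5 equiv), ClCH2CH2Cl, 60 °C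
Reagents that add atoms: none
Why: Palladium-catalysed asymmetric conjugate addition of an arylboronic acid to a chromone: the aryl–palladium species (divalent palladium) adds to one face of C2 under control of the pyridine–oxazoline ligand and water protonates the palladium enolate, so C2 is set as S by the catalyst.

Step 3
Reactants: 6 1-[4-(benzyloxy)phenyl]ethan-1-one
Product: 8 2-[4-(benzyloxy)phenyl]-2-oxoacetaldehyde (anhydrous, used at once), via glyoxal hydrate 7 (not isolated)
Conditions: SeO2 (1.2 equiv), 1,4-dioxane/H2O (30:1), 100 °C; filter; toluene azeotrope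
Reagents that add atoms: selenium dioxide, O=[Se]=O
Why: Riley oxidation of the enolisable methyl ketone gives the 1,2-dicarbonyl compound, and azeotropic drying converts the hydrate into the free, non-enolisable aldehyde needed as the aldol acceptor.

Step 4
Reactants: 5 (2S)-5,7-bis(benzyloxy)-2-(4-methoxyphenyl)chroman-4-one; 8 2-[4-(benzyloxy)phenyl]-2-oxoacetaldehyde
Product: 11 (2R,3E)-5,7-bis(benzyloxy)-3-{2-[4-(benzyloxy)phenyl]-2-oxoethylidene}-2-(4-methoxyphenyl)chroman-4-one, via lithium aldolate 9 (not isolated), via mesylate 10 (not isolated)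
Conditions: LiN(SiMe3)2 (1.05 equiv), THF, −78 °C; 8 (1.2 equiv), −78 °C; then MsCl (1.5 equiv), Et3N (3 equiv), −78 → 0 °C
Reagents that add atoms: none
Why: Aldol addition of the kinetic lithium enolate (C3 is the only enolisable position and C2 is not touched at −78 °C) to the aldehyde carbon of the glyoxal, followed by mesylation and E1cB elimination (aldol condensation), gives the enedione with the aroyl group anti to C4=O (E), which forces the C2 aryl group pseudo-axial.

Step 5
Reactants: 11 (2R,3E)-5,7-bis(benzyloxy)-3-{2-[4-(benzyloxy)phenyl]-2-oxoethylidene}-2-(4-methoxyphenyl)chroman-4-one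
Product: 12 (2R,3E)-5,7-bis(benzyloxy)-3-{(2S)-2-[4-(benzyloxy)phenyl]-2-hydroxyethylidene}-2-(4-methoxyphenyl)chroman-4-one
Conditions: (R)-1-methyl-3,3-diphenyltetrahydro-1H,3H-pyrrolo[1,2-c][1,3,2]oxazaborole ((R)-Me-CBS, 20 mol%), catecholborane (1.5 equiv), toluene, −78 °C; MeOH, then pH 7 buffer
Reagents that add atoms: none
Why: Corey–Bakshi–Shibata reduction is 1,2-selective at −78 °C and attacks only the unhindered aroyl ketone (the chromanone carbonyl is a hindered vinylogous carbonate); with the 4-benzyloxyphenyl group acting as the large substituent, the (R)-catalyst gives the (S)-carbinol at C2'.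

Step 6
Reactants: 13 2,4,6-trihydroxybenzaldehyde
Product: 14 2,4-bis(benzyloxy)-6-hydroxybenzaldehyde
Conditions: BnBr (2.1 equiv), K2CO3 (2.2 equiv), DMF, 0 °C → rt
Reagents that add atoms: benzyl bromide, BrCc1ccccc1
Why: Williamson ether synthesis alkylates the 4-OH and one ortho OH, while the second ortho OH stays free because it is hydrogen-bonded to the formyl group.

Step 7
Reactants: 12 (2R,3E)-5,7-bis(benzyloxy)-3-{(2S)-2-[4-(benzyloxy)phenyl]-2-hydroxyethylidene}-2-(4-methoxyphenyl)chroman-4-one; 14 2,4-bis(benzyloxy)-6-hydroxybenzaldehyde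
Product: 15 2,4-bis(benzyloxy)-6-{(1R,2E)-1-[4-(benzyloxy)phenyl]-2-[(2R)-5,7-bis(benzyloxy)-2-(4-methoxyphenyl)-4-oxochroman-3-ylidene]ethoxy}benzaldehyde
Conditions: PPh3 (1.5 equiv), diisopropyl azodicarboxylate (1.5 equiv), toluene, 0 °C → rt
Reagents that add atoms: none
Why: Mitsunobu reaction: the acidic phenol displaces the oxyphosphonium by SN2 with inversion, turning the (S)-alcohol into the (R)-aryl ether at C2'; SN2' attack is blocked because C3 is fully substituted and the electron-poor enone disfavours ionisation.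

Step 8
Reactants: 15 2,4-bis(benzyloxy)-6-{(1R,2E)-1-[4-(benzyloxy)phenyl]-2-[(2R)-5,7-bis(benzyloxy)-2-(4-methoxyphenyl)-4-oxochroman-3-ylidene]ethoxy}benzaldehyde
Product: 16 (2S,2'R,3S,3'S)-5,5',7,7'-tetrakis(benzyloxy)-2'-[4-(benzyloxy)phenyl]-2-(4-methoxyphenyl)-[3,3'-bichromane]-4,4'-dione
Conditions: 6,7-dihydro-2-(pentafluorophenyl)-5H-pyrrolo[2,1-c][1,2,4]triazol-2-ium tetrafluoroborate (20 mol%), KN(SiMe3)2 (18 mol%), toluene, 23 °C, HN(SiMe3)2 pumped off; then 15 (0.02 M), 23 °C, 6–12 h; AcOH quench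
Reagents that add atoms: none
Why: Intramolecular Stetter reaction: the triazolylidene turns the aldehyde into a Breslow intermediate (acyl anion equivalent) that adds 6-exo to the enone β-carbon C3' and passes its O–H proton to C3 on the same face (syn hydroacylation), and that face is fixed by two cooperating substrate elements (the allylic-strain conformer of the (R)-ether carbon, with H in the alkene plane and the aryloxy tether on one face, and the pseudo-axial C2 aryl group shielding the other face), so C3' forms as S (trans to the C2' aryl) and C3 as S (new H anti to, and the C3 substituent cis to, the C2 aryl).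

Step 9
Reactants: 16 (2S,2'R,3S,3'S)-5,5',7,7'-tetrakis(benzyloxy)-2'-[4-(benzyloxy)phenyl]-2-(4-methoxyphenyl)-[3,3'-bichromane]-4,4'-dione
Product: 17 (2S,2'R,3S,3'S)-5,5',7,7'-tetrahydroxy-2'-(4-hydroxyphenyl)-2-(4-methoxyphenyl)-[3,3'-bichromane]-4,4'-dione (CNP0196568.4)
Conditions: H2 (1 atm), 10% Pd/C, EtOAc/THF (1:1), rt
Reagents that add atoms: none
Why: Catalytic hydrogenolysis removes the five aryl benzyl ethers under neutral conditions, so the methyl ether, the ketones and the four stereocentres (including the epimerisable cis C3) are left as they are.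

**Compound list**

1 | 1-[2,4-bis(benzyloxy)-6-hydroxyphenyl]ethan-1-one | CC(=O)c1c(O)cc(OCc2ccccc2)cc1OCc1ccccc1 | starting material
2 | (E)-1-[2,4-bis(benzyloxy)-6-hydroxyphenyl]-3-(dimethylamino)prop-2-en-1-one | CN(C)/C=C/C(=O)c1c(O)cc(OCc2ccccc2)cc1OCc1ccccc1 | intermediate (not isolated)
3 | 5,7-bis(benzyloxy)-4H-chromen-4-one | O=c1ccoc2cc(OCc3ccccc3)cc(OCc3ccccc3)c12 | intermediate
4 | (4-methoxyphenyl)boronic acid | COc1ccc(B(O)O)cc1 | starting material
5 | (2S)-5,7-bis(benzyloxy)-2-(4-methoxyphenyl)chroman-4-one | COc1ccc([C@H]2Oc3cc(OCc4ccccc4)cc(OCc4ccccc4)c3C(=O)C2)cc1 | intermediate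
6 | 1-[4-(benzyloxy)phenyl]ethan-1-one | CC(=O)c1ccc(OCc2ccccc2)cc1 | starting material
7 | 1-[4-(benzyloxy)phenyl]-2,2-dihydroxyethan-1-one (glyoxal hydrate) | OC(O)C(=O)c1ccc(OCc2ccccc2)cc1 | intermediate (not isolated)
8 | 2-[4-(benzyloxy)phenyl]-2-oxoacetaldehyde | O=CC(=O)c1ccc(OCc2ccccc2)cc1 | intermediate
9 | lithium alkoxide of (2S)-5,7-bis(benzyloxy)-3-{2-[4-(benzyloxy)phenyl]-1-hydroxy-2-oxoethyl}-2-(4-methoxyphenyl)chroman-4-one (mixture at C3 and the carbinol carbon) | COc1ccc([C@H]2Oc3cc(OCc4ccccc4)cc(OCc4ccccc4)c3C(=O)C2C([O-])C(=O)c2ccc(OCc3ccccc3)cc2)cc1.[Li+] | intermediate (not isolated)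
10 | methanesulfonate of the aldol adduct, (2S)-5,7-bis(benzyloxy)-3-{2-[4-(benzyloxy)phenyl]-1-(methylsulfonyloxy)-2-oxoethyl}-2-(4-methoxyphenyl)chroman-4-one (mixture at C3 and the sulfonate carbon) | COc1ccc([C@H]2Oc3cc(OCc4ccccc4)cc(OCc4ccccc4)c3C(=O)C2C(OS(C)(=O)=O)C(=O)c2ccc(OCc3ccccc3)cc2)cc1 | intermediate (not isolated)
11 | (2R,3E)-5,7-bis(benzyloxy)-3-{2-[4-(benzyloxy)phenyl]-2-oxoethylidene}-2-(4-methoxyphenyl)chroman-4-one | COc1ccc([C@H]2Oc3cc(OCc4ccccc4)cc(OCc4ccccc4)c3C(=O)/C2=C/C(=O)c2ccc(OCc3ccccc3)cc2)cc1 | intermediate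
12 | (2R,3E)-5,7-bis(benzyloxy)-3-{(2S)-2-[4-(benzyloxy)phenyl]-2-hydroxyethylidene}-2-(4-methoxyphenyl)chroman-4-one | COc1ccc([C@H]2Oc3cc(OCc4ccccc4)cc(OCc4ccccc4)c3C(=O)/C2=C/[C@H](O)c2ccc(OCc3ccccc3)cc2)cc1 | intermediate
13 | 2,4,6-trihydroxybenzaldehyde | O=Cc1c(O)cc(O)cc1O | starting material
14 | 2,4-bis(benzyloxy)-6-hydroxybenzaldehyde | O=Cc1c(O)cc(OCc2ccccc2)cc1OCc1ccccc1 | intermediate
15 | 2,4-bis(benzyloxy)-6-{(1R,2E)-1-[4-(benzyloxy)phenyl]-2-[(2R)-5,7-bis(benzyloxy)-2-(4-methoxyphenyl)-4-oxochroman-3-ylidene]ethoxy}benzaldehyde | COc1ccc([C@H]2Oc3cc(OCc4ccccc4)cc(OCc4ccccc4)c3C(=O)/C2=C/[C@@H](Oc2cc(OCc3ccccc3)cc(OCc3ccccc3)c2C=O)c2ccc(OCc3ccccc3)cc2)cc1 | intermediate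
16 | (2S,2'R,3S,3'S)-5,5',7,7'-tetrakis(benzyloxy)-2'-[4-(benzyloxy)phenyl]-2-(4-methoxyphenyl)-[3,3'-bichromane]-4,4'-dione | COc1ccc([C@H]2Oc3cc(OCc4ccccc4)cc(OCc4ccccc4)c3C(=O)[C@H]2[C@@H]2C(=O)c3c(OCc4ccccc4)cc(OCc4ccccc4)cc3O[C@H]2c2ccc(OCc3ccccc3)cc2)cc1 | intermediate
17 | (2S,2'R,3S,3'S)-5,5',7,7'-tetrahydroxy-2'-(4-hydroxyphenyl)-2-(4-methoxyphenyl)-[3,3'-bichromane]-4,4'-dione | COc1ccc([C@H]2Oc3cc(O)cc(O)c3C(=O)[C@H]2[C@@H]2C(=O)c3c(O)cc(O)cc3O[C@H]2c2ccc(O)cc2)cc1 | target

**Step count and risks**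

Total steps: 9. Longest linear sequence: 7 (steps 1, 2, 4, 5, 7, 8, 9).

Most likely to fail:

Step 8 (Stetter ring closure). The aldehyde is electron-rich and flanked by two ortho oxygens, so Breslow-intermediate formation may be slow. The catalytic base could also epimerise the cis C3 centre or move the alkene into the ring to give a flavone. Fallback, setting out from 15 and returning at 16: oxidise the aldehyde (NaClO2, NaH2PO4, 2-methyl-2-butene, t-BuOH/H2O) to the carboxylic acid F1, convert it with (PhSe)2 and PBu3 in CH2Cl2 into the Se-phenyl selenoester F2, and treat this with Bu3SnH and AIBN in benzene at 80 °C. The nucleophilic aroyl radical closes the same C4'–C3' bond 6-exo through the same allylic-strain conformer, and the stannane delivers hydrogen to the C3 radical anti to the pseudo-axial aryl group, giving 16.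

Step 7 (Mitsunobu). The carbinol is 4-alkoxybenzylic and allylic, so partial ionisation of the oxyphosphonium could erode the C2' configuration. Fallback, setting out from 11 and returning at 15: reduce 11 with the mirror-image (S)-Me-CBS catalyst and catecholborane to the epimeric (R)-alcohol F3, acylate it with ClCO2Me and pyridine to the methyl carbonate F4, and couple this with phenol 14 using Pd(PPh3)4 (5 mol%) in THF at rt. Ionisation and phenoxide attack at the benzylic terminus remote from the ketone both proceed with inversion, so the net retention gives the same (R)-ether 15.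

Step 4 (aldol condensation). The enedione has an acidic C2–H (γ to the aroyl ketone) and can tautomerise to the 3-phenacylflavone under base. Anhydrous arylglyoxal also oligomerises, and E/Z mixtures are possible. Fallback, setting out from 5 and returning at 11: alkylate the lithium enolate of 5 (LiN(SiMe3)2, THF, −78 °C) with 2-bromo-1-[4-(benzyloxy)phenyl]ethan-1-one to give the trans phenacyl ketone F5. Deprotonate its CH2 group with LiN(SiMe3)2 and trap with PhSeCl to give the selenide F6. Oxidise this with H2O2 and pyridine in CH2Cl2 at 0 °C to the selenoxide F7, which undergoes syn-elimination towards C3–H to give 11 without any amine base.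

Further compounds

F1 | step 8 | 2,4-bis(benzyloxy)-6-{(1R,2E)-1-[4-(benzyloxy)phenyl]-2-[(2R)-5,7-bis(benzyloxy)-2-(4-methoxyphenyl)-4-oxochroman-3-ylidene]ethoxy}benzoic acid | COc1ccc([C@H]2Oc3cc(OCc4ccccc4)cc(OCc4ccccc4)c3C(=O)/C2=C/[C@@H](Oc2cc(OCc3ccccc3)cc(OCc3ccccc3)c2C(=O)O)c2ccc(OCc3ccccc3)cc2)cc1
F2 | step 8 | Se-phenyl 2,4-bis(benzyloxy)-6-{(1R,2E)-1-[4-(benzyloxy)phenyl]-2-[(2R)-5,7-bis(benzyloxy)-2-(4-methoxyphenyl)-4-oxochroman-3-ylidene]ethoxy}benzenecarboselenoate | COc1ccc([C@H]2Oc3cc(OCc4ccccc4)cc(OCc4ccccc4)c3C(=O)/C2=C/[C@@H](Oc2cc(OCc3ccccc3)cc(OCc3ccccc3)c2C(=O)[Se]c2ccccc2)c2ccc(OCc3ccccc3)cc2)cc1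
F3 | step 7 | (2R,3E)-5,7-bis(benzyloxy)-3-{(2R)-2-[4-(benzyloxy)phenyl]-2-hydroxyethylidene}-2-(4-methoxyphenyl)chroman-4-one | COc1ccc([C@H]2Oc3cc(OCc4ccccc4)cc(OCc4ccccc4)c3C(=O)/C2=C/[C@@H](O)c2ccc(OCc3ccccc3)cc2)cc1
F4 | step 7 | (1R,2E)-1-[4-(benzyloxy)phenyl]-2-[(2R)-5,7-bis(benzyloxy)-2-(4-methoxyphenyl)-4-oxochroman-3-ylidene]ethyl methyl carbonate | COc1ccc([C@H]2Oc3cc(OCc4ccccc4)cc(OCc4ccccc4)c3C(=O)/C2=C/[C@@H](OC(=O)OC)c2ccc(OCc3ccccc3)cc2)cc1
F5 | step 4 | (2S,3R)-5,7-bis(benzyloxy)-3-{2-[4-(benzyloxy)phenyl]-2-oxoethyl}-2-(4-methoxyphenyl)chroman-4-one | COc1ccc([C@H]2Oc3cc(OCc4ccccc4)cc(OCc4ccccc4)c3C(=O)[C@@H]2CC(=O)c2ccc(OCc3ccccc3)cc2)cc1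
F6 | step 4 | (2S,3R)-5,7-bis(benzyloxy)-3-{2-[4-(benzyloxy)phenyl]-2-oxo-1-(phenylselanyl)ethyl}-2-(4-methoxyphenyl)chroman-4-one (mixture at the selenium-bearing carbon) | COc1ccc([C@H]2Oc3cc(OCc4ccccc4)cc(OCc4ccccc4)c3C(=O)[C@@H]2C([Se]c2ccccc2)C(=O)c2ccc(OCc3ccccc3)cc2)cc1
F7 | step 4 | selenoxide of F6, (2S,3R)-5,7-bis(benzyloxy)-3-{2-[4-(benzyloxy)phenyl]-2-oxo-1-(phenylseleninyl)ethyl}-2-(4-methoxyphenyl)chroman-4-one | COc1ccc([C@H]2Oc3cc(OCc4ccccc4)cc(OCc4ccccc4)c3C(=O)[C@@H]2C([Se](=O)c2ccccc2)C(=O)c2ccc(OCc3ccccc3)cc2)cc1
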